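**Retrosynthetic overview**
- The acid comes from its methyl ester by saponification.
- The 1,2-dioxane, the only ring, is closed last by forming the C3–O bond: an enantioselective 6-exo peroxy-Michael addition of an acyclic α-methoxy hydroperoxide to an (E)-enoate, followed by anomeric equilibration at C6.
- The hydroperoxy ketal comes from a δ-keto-(E)-enoate, H2O2 and MeOH.
- The keto enoate comes from a γ-keto aldehyde by Wittig olefination; the keto aldehyde comes from a Weinreb amide and an acetal Grignard reagent.
- The (E)-enyne comes from Sonogashira coupling of the hex-5-ynoic Weinreb amide with (E)-1-iodoundeca-1,10-diene, itself made from dec-9-enal by Takai olefination.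

**Assumptions and catalyst**
- Assumption: dec-9-enal is bought as such; if only dec-9-en-1-ol is at hand, it is oxidised first (one extra step).
- Assumption: the (S) form of catalyst A is taken to give 3S in step 7; the sense of induction of this new reaction must be confirmed, and the mirror-image catalyst (from D-tert-leucine) is used in the same step if it is opposite.
- Catalyst A is 1-[3,5-bis(trifluoromethyl)phenyl]-3-[(2S)-3,3-dimethyl-1-{[tris(4-methoxyphenyl)-λ5-phosphanylidene]amino}butan-2-yl]thiourea, SMILES COc1ccc(cc1)P(=NC[C@@H](NC(=S)Nc1cc(cc(c1)C(F)(F)F)C(F)(F)F)C(C)(C)C)(c1ccc(OC)cc1)c1ccc(OC)cc1. It is made beforehand by Staudinger reaction of the corresponding azide with P(4-MeOC6H4)3.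

**Route**

Step 1
Reactants: 1 dec-9-enal; 2 iodoform
Product: 3 (1E)-1-iodoundeca-1,10-diene
Conditions: CrCl2 (6 equiv), dioxane/THF 6:1, 0 °C to rt
Reagents that add atoms: none
Why: Takai olefination, in which the gem-dichromium species made from CHI3 and CrCl2 adds to the aldehyde and anti-eliminates to the E-vinyl iodide (about 10:1 E/Z in dioxane/THF) while the remote terminal alkene is inert.

Step 2
Reactants: 4 hex-5-ynoic acid; 5 N,O-dimethylhydroxylamine hydrochloride
Product: 7 N-methoxy-N-methylhex-5-ynamide, via 1-(1H-imidazol-1-yl)hex-5-yn-1-one 6 (not isolated)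
Conditions: CDI, CH2Cl2, rt; then 5, rt
Reagents that add atoms: none
Why: Amide coupling through the acyl imidazolide, with the imidazole set free taking up the HCl of the amine salt.

Step 3
Reactants: 7 N-methoxy-N-methylhex-5-ynamide; 3 (1E)-1-iodoundeca-1,10-diene
Product: 8 (7E)-N-methoxy-N-methylheptadeca-7,16-dien-5-ynamide
Conditions: PdCl2(PPh3)2 (2 mol%), CuI (4 mol%), Et3N, THF, degassed, rt
Reagents that add atoms: none
Why: Sonogashira coupling, in which oxidative addition of the vinyl iodide to zerovalent palladium, transmetalation from the copper acetylide and reductive elimination all proceed with retention, so the E geometry of 3 is carried into the enyne.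

Step 4
Reactants: 8 (7E)-N-methoxy-N-methylheptadeca-7,16-dien-5-ynamide; 9 [2-(1,3-dioxan-2-yl)ethyl]magnesium bromide (commercial 0.5 M solution in THF)
Product: 10 (9E)-1-(1,3-dioxan-2-yl)nonadeca-9,18-dien-7-yn-3-one
Conditions: THF, 0 °C; cold 1 M HCl quench
Reagents that add atoms: none
Why: Weinreb ketone synthesis, in which the magnesium-chelated tetrahedral adduct survives until the quench so that only one addition occurs, and the 1,3-dioxane tolerates the brief cold acid.

Step 5
Reactants: 10 (9E)-1-(1,3-dioxan-2-yl)nonadeca-9,18-dien-7-yn-3-one; 11 methyl (triphenyl-λ5-phosphanylidene)acetate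
Product: 13 methyl (2E,12E)-6-oxodocosa-2,12,21-trien-10-ynoate, via (10E)-4-oxoicosa-10,19-dien-8-ynal 12 (not isolated)
Conditions: 2 M HCl, THF, 45 °C; extract and dry; then 11, CH2Cl2, rt
Reagents that add atoms: none
Why: Acetal hydrolysis frees the γ-keto aldehyde, and the stabilised ylide then reacts only at the aldehyde in a Wittig olefination that gives the 2E-enoate (E/Z above 20:1).

Step 6
Reactants: 13 methyl (2E,12E)-6-oxodocosa-2,12,21-trien-10-ynoate
Product: 14 methyl (2E,12E)-6-hydroperoxy-6-methoxydocosa-2,12,21-trien-10-ynoate (racemic at C6)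
Conditions: urea–H2O2 adduct (5 equiv), Sc(OTf)3 (10 mol%), MeOH, rt; quick chromatography
Reagents that add atoms: hydrogen peroxide–urea adduct, NC(N)=O.OO; methanol, CO
Why: Lewis-acid-catalysed peroxyketalisation, in which the methoxy oxocarbenium ion formed from the ketone in MeOH is trapped by H2O2 to give the α-methoxy hydroperoxide while the enoate, enyne and terminal alkene are untouched.

Step 7
Reactants: 14 methyl (2E,12E)-6-hydroperoxy-6-methoxydocosa-2,12,21-trien-10-ynoate
Product: 16 methyl 2-[(3S,6R)-6-[(6E)-hexadeca-6,15-dien-4-yn-1-yl]-6-methoxy-1,2-dioxan-3-yl]acetate, via C6-epimer mixture of the (3S)-dioxane ester 15 (not isolated)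
Conditions: catalyst A (10 mol%), toluene, 4 Å MS, −20 °C; then MeOH, CSA (0.3 equiv), 0 °C to rt
Reagents that add atoms: none
Why: Proposed new method: the iminophosphorane of catalyst A deprotonates the hydroperoxide and its thiourea binds the enoate carbonyl, so the tight peroxide/iminophosphonium ion pair closes 6-exo-trig on one alkene face and forms the C3–O bond as 3S for both ketal epimers (the closest known reaction type is the iminophosphorane-catalysed enantioselective intramolecular oxa-Michael addition of alcohols to unactivated α,β-unsaturated esters, together with the racemic amine-mediated peroxy-Michael closure of such hydroperoxy ketals), and the CSA/MeOH treatment that follows ionises the ketal to the cyclic peroxycarbenium ion and returns MeOH axially, funnelling the C6 epimers to the anomerically favoured 6R isomer with both carbon substituents equatorial.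

Step 8
Reactants: 16 methyl 2-[(3S,6R)-6-[(6E)-hexadeca-6,15-dien-4-yn-1-yl]-6-methoxy-1,2-dioxan-3-yl]acetate
Product: 17 2-[(3S,6R)-6-[(6E)-hexadeca-6,15-dien-4-yn-1-yl]-6-methoxy-1,2-dioxan-3-yl]acetic acid
Conditions: LiOH (3 equiv), THF/H2O 3:1, 0 °C; then 0.5 M HCl to pH 4 at 0 °C
Reagents that add atoms: lithium hydroxide, [Li+].[OH-]
Why: Saponification (ester hydrolysis by acyl substitution) at 0 °C outpaces enolisation of the β-peroxy ester, so the dialkyl peroxyketal and both stereocentres are kept.

**Compound list**

1 | dec-9-enal | C=CCCCCCCCC=O | starting material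
2 | iodoform (triiodomethane) | IC(I)I | starting material
3 | (1E)-1-iodoundeca-1,10-diene | C=CCCCCCCC/C=C/I | intermediate
4 | hex-5-ynoic acid | C#CCCCC(=O)O | starting material
5 | N,O-dimethylhydroxylamine hydrochloride | CNOC.Cl | starting material
6 | 1-(1H-imidazol-1-yl)hex-5-yn-1-one | C#CCCCC(=O)n1ccnc1 | intermediate
7 | N-methoxy-N-methylhex-5-ynamide | C#CCCCC(=O)N(C)OC | intermediate
8 | (7E)-N-methoxy-N-methylheptadeca-7,16-dien-5-ynamide | C=CCCCCCCC/C=C/C#CCCCC(=O)N(C)OC | intermediate
9 | [2-(1,3-dioxan-2-yl)ethyl]magnesium bromide | Br[Mg]CCC1OCCCO1 | starting material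
10 | (9E)-1-(1,3-dioxan-2-yl)nonadeca-9,18-dien-7-yn-3-one | C=CCCCCCCC/C=C/C#CCCCC(=O)CCC1OCCCO1 | intermediate
11 | methyl (triphenyl-λ5-phosphanylidene)acetate | COC(=O)C=P(c1ccccc1)(c1ccccc1)c1ccccc1 | starting material
12 | (10E)-4-oxoicosa-10,19-dien-8-ynal | C=CCCCCCCC/C=C/C#CCCCC(=O)CCC=O | intermediate
13 | methyl (2E,12E)-6-oxodocosa-2,12,21-trien-10-ynoate | C=CCCCCCCC/C=C/C#CCCCC(=O)CC/C=C/C(=O)OC | intermediate
14 | methyl (2E,12E)-6-hydroperoxy-6-methoxydocosa-2,12,21-trien-10-ynoate (racemic at C6) | C=CCCCCCCC/C=C/C#CCCCC(OC)(OO)CC/C=C/C(=O)OC | intermediate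
15 | methyl 2-[(3S)-6-[(6E)-hexadeca-6,15-dien-4-yn-1-yl]-6-methoxy-1,2-dioxan-3-yl]acetate, mixture of C6 epimers | C=CCCCCCCC/C=C/C#CCCCC1(OC)CC[C@@H](CC(=O)OC)OO1 | intermediate
16 | methyl 2-[(3S,6R)-6-[(6E)-hexadeca-6,15-dien-4-yn-1-yl]-6-methoxy-1,2-dioxan-3-yl]acetate | C=CCCCCCCC/C=C/C#CCCC[C@]1(OC)CC[C@@H](CC(=O)OC)OO1 | intermediate
17 | 2-[(3S,6R)-6-[(6E)-hexadeca-6,15-dien-4-yn-1-yl]-6-methoxy-1,2-dioxan-3-yl]acetic acid | C=CCCCCCCC/C=C/C#CCCC[C@]1(OC)CC[C@@H](CC(=O)O)OO1 | target

**Step count and risks**

Total step count: 8. Longest linear sequence: 7 steps (from 4 through steps 2 to 8; the branch from 1 to 3 joins in step 3).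

The three steps most likely to fail:

Step 7 (the proposed new cyclisation). Three things can go wrong:
- the peroxide anion may attack the phosphorus of the protonated catalyst and destroy it;
- the ketal enantiomer that is mismatched with the catalyst may close with lower face selectivity, which lowers the ee because the later equilibration corrects C6 but not C3;
- the strong base may trigger retro-Michael opening or Kornblum–DeLaMare cleavage.

The fallback uses known chemistry, sets out from 12 (isolated after the hydrolysis half of step 5) and comes back to the route at 17. Wittig reaction of 12 with (triphenylphosphoranylidene)acetaldehyde in warm toluene gives the keto enal (2E,12E)-6-oxodocosa-2,12,21-trien-10-ynal F4. The known iminium-catalysed asymmetric β-peroxidation of enals follows, with a diarylprolinol silyl ether as catalyst and 2-methoxypropan-2-yl hydroperoxide as nucleophile; it forms the C3–O bond intermolecularly and gives (3S,12E)-3-[(2-methoxypropan-2-yl)peroxy]-6-oxodocosa-12,21-dien-10-ynal F5. Pinnick oxidation (NaClO2, NaH2PO4, 2-methylbut-2-ene, tBuOH/H2O) gives (3S,12E)-3-[(2-methoxypropan-2-yl)peroxy]-6-oxodocosa-12,21-dien-10-ynoic acid F6. PPTS in MeOH then removes the 2-methoxypropan-2-yl group; the freed hydroperoxide closes onto the C6 ketone and is ketalised by MeOH under the same thermodynamic control, giving 17.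

Step 6 (peroxyketalisation). The reaction is an equilibrium and can stall as a mixture of ketone, dimethyl ketal and gem-dihydroperoxide. The fallback sets out from 13 and comes back at 14. HC(OMe)3 and PPTS in MeOH give the isolated ketal methyl (2E,12E)-6,6-dimethoxydocosa-2,12,21-trien-10-ynoate F3. Anhydrous ethereal H2O2 with catalytic CSA at 0 °C then exchanges one methoxy group for the hydroperoxide under water-free conditions, giving 14.

Step 5 (acetal hydrolysis and Wittig). Warm aqueous acid may hydrolyse the 1,3-dioxane only slowly and may convert the γ-keto aldehyde into a furan or aldol products. The fallback sets out from 8 and comes back at 12, avoiding acid by reaching the aldehyde through oxidation. Addition of [3-(tert-butyldimethylsilyloxy)propyl]magnesium bromide to 8 gives (10E)-1-[(tert-butyldimethylsilyl)oxy]icosa-10,19-dien-8-yn-4-one F1. TBAF buffered with AcOH gives (10E)-1-hydroxyicosa-10,19-dien-8-yn-4-one F2. Dess–Martin periodinane with NaHCO3 oxidises F2 to 12, which is taken on with 11 as in the second half of step 5.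

Further compounds
F1 | step 5 | (10E)-1-[(tert-butyldimethylsilyl)oxy]icosa-10,19-dien-8-yn-4-one | C=CCCCCCCC/C=C/C#CCCCC(=O)CCCO[Si](C)(C)C(C)(C)C
F2 | step 5 | (10E)-1-hydroxyicosa-10,19-dien-8-yn-4-one | C=CCCCCCCC/C=C/C#CCCCC(=O)CCCO
F3 | step 6 | methyl (2E,12E)-6,6-dimethoxydocosa-2,12,21-trien-10-ynoate | C=CCCCCCCC/C=C/C#CCCCC(OC)(OC)CC/C=C/C(=O)OC
F4 | step 7 | (2E,12E)-6-oxodocosa-2,12,21-trien-10-ynal | C=CCCCCCCC/C=C/C#CCCCC(=O)CC/C=C/C=O
F5 | step 7 | (3S,12E)-3-[(2-methoxypropan-2-yl)peroxy]-6-oxodocosa-12,21-dien-10-ynal | C=CCCCCCCC/C=C/C#CCCCC(=O)CC[C@@H](CC=O)OOC(C)(C)OC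
F6 | step 7 | (3S,12E)-3-[(2-methoxypropan-2-yl)peroxy]-6-oxodocosa-12,21-dien-10-ynoic acid | C=CCCCCCCC/C=C/C#CCCCC(=O)CC[C@@H](CC(=O)O)OOC(C)(C)OC
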